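**Retrosynthetic overview**
1. Quinone 9 ⇒ phenol 7: the para C–H of the phenol becomes C=O (last step, C–O bond formation by a new N-oxyl oxygen transfer).
2. 7 ⇒ allylphenol 4 + 1-tetracosene 5 (cross-metathesis, then hydrogenation; 3 + 22 carbons give the pentacosyl chain).
3. 4 ⇒ allyl aryl ether 3 (aromatic Claisen; the C–O bond of 3 fixes the chain on the carbon between OH and CH3).
4. 3 ⇒ 2-methoxy-5-methylphenol 1 + allyl bromide 2 (O-allylation).
5. No ring is built: the benzene ring of 1 is carried through and becomes the quinone ring in step 4.

Assumption: the target is achiral (no stereocentre, no stereogenic double bond), so no stereochemistry has to be set; the side chain is read from the SMILES as unbranched pentacosyl (C25).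

**Step 1**
Reactants: 1 2-methoxy-5-methylphenol; 2 allyl bromide (1.2 equiv)
Product: 3 1-(allyloxy)-2-methoxy-5-methylbenzene
Conditions: K2CO3 (1.5 equiv), acetone, reflux, 6 h
Reagents that add atoms: none
Why: Williamson ether synthesis; the phenoxide is alkylated on oxygen by the unhindered primary allylic bromide (SN2), and no stereocentre is formed.

**Step 2**
Reactants: 3 1-(allyloxy)-2-methoxy-5-methylbenzene
Product: 4 2-allyl-6-methoxy-3-methylphenol
Conditions: N,N-diethylaniline, 200 °C, sealed tube, argon, 8 h
Reagents that add atoms: none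
Why: aromatic Claisen rearrangement; of the two ortho carbons only the one next to CH3 carries hydrogen (the other bears OCH3), so the [3,3] shift and tautomerisation put the allyl group between OH and CH3.

**Step 3**
Reactants: 4 2-allyl-6-methoxy-3-methylphenol; 5 1-tetracosene (3 equiv)
Product: 7 6-methoxy-3-methyl-2-pentacosylphenol, via alkenylphenol 6 (not isolated)
Conditions: second-generation Grubbs catalyst RuCl2(=CHPh)(H2IMes)(PCy3) (3 mol %), CH2Cl2, 40 °C, 12 h; then solvent change, 10% Pd/C, H2 (1 atm), EtOAc/THF, 40 °C
Reagents that add atoms: none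
Why: olefin cross-metathesis of two terminal alkenes (excess 5 and loss of ethylene favour the cross product, free phenols are tolerated), followed by catalytic hydrogenation that converts both E and Z isomers of 6 into the saturated chain.

**Step 4**
Reactants: 7 6-methoxy-3-methyl-2-pentacosylphenol
Product: 9 5-methoxy-2-methyl-3-pentacosylcyclohexa-2,5-diene-1,4-dione, via aryloxyphthalimide 8 (not isolated)
Conditions: N-hydroxyphthalimide (2.4 equiv), PhI(OAc)2 (1.2 equiv), MeCN/CH2Cl2 1:1, rt, 10 min; then 7 in CH2Cl2 added over 20 min, 0 °C; then pyridine (2 equiv), rt, 1 h, dark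
Reagents that add atoms: N-hydroxyphthalimide, O=C1c2ccccc2C(=O)N1O
Why: Proposed new method: a Teuber-type oxygen-atom transfer from an organic N-oxyl in a water-free, homogeneous medium that dissolves the waxy phenol; phthalimide-N-oxyl (made beforehand from N-hydroxyphthalimide and the trivalent iodine oxidant PhI(OAc)2, so no free oxidant meets 7) abstracts the phenolic hydrogen (O–H about 83 kcal/mol in 7 against 88 in N-hydroxyphthalimide), a second N-oxyl combines with the phenoxyl radical at C4, the only hydrogen-bearing carbon of high spin density (C2 and C6 are substituted and add reversibly), which forms the new C–O bond, and after tautomerisation to 8 pyridine triggers heterolysis of the weak N–O bond with loss of phthalimide (pKa 8.3) to give the quinone carbonyl; the closest known reaction types are the Teuber oxidation of phenols with Fremy's salt (same hydrogen abstraction, radical coupling and N–O cleavage) and the base-induced Kornblum–DeLaMare-type fragmentation of N-alkoxyphthalimides to carbonyl compounds, but to my knowledge this N-oxyl has not been used as the oxygen donor for a phenol-to-para-quinone oxidation.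

**Compound list**
1 | 2-methoxy-5-methylphenol | COc1ccc(C)cc1O | starting material
2 | allyl bromide (3-bromoprop-1-ene) | C=CCBr | starting material
3 | 1-(allyloxy)-2-methoxy-5-methylbenzene | C=CCOc1cc(C)ccc1OC | intermediate
4 | 2-allyl-6-methoxy-3-methylphenol | C=CCc1c(C)ccc(OC)c1O | intermediate
5 | 1-tetracosene | CCCCCCCCCCCCCCCCCCCCCCC=C | starting material
6 | 6-methoxy-3-methyl-2-[(2E)-pentacos-2-en-1-yl]phenol (E major, some Z, formed in the flask) | CCCCCCCCCCCCCCCCCCCCCC/C=C/Cc1c(C)ccc(OC)c1O | intermediate
7 | 6-methoxy-3-methyl-2-pentacosylphenol | CCCCCCCCCCCCCCCCCCCCCCCCCc1c(C)ccc(OC)c1O | intermediate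
8 | 2-[(4-hydroxy-5-methoxy-2-methyl-3-pentacosylphenyl)oxy]isoindoline-1,3-dione (formed in the flask) | CCCCCCCCCCCCCCCCCCCCCCCCCc1c(C)c(ON2C(=O)c3ccccc3C2=O)cc(OC)c1O | intermediate
9 | 5-methoxy-2-methyl-3-pentacosylcyclohexa-2,5-diene-1,4-dione (2-methoxy-5-methyl-6-pentacosyl-1,4-benzoquinone, CNP0536469.0) | CCCCCCCCCCCCCCCCCCCCCCCCCC1=C(C)C(=O)C=C(OC)C1=O | target

**Totals**
Total step count: 4. Longest linear sequence: 4 (1 → 3 → 4 → 7 → 9).

**Three steps most likely to fail**

Step 4 (the proposed new step). Risks: the N-oxyl decays by self-reaction before it is used; two phenoxyl radicals couple para–para (biphenol or diphenoquinone) if the N-oxyl is not in excess; the reaction stalls at 8; some hydrogen abstraction occurs at the benzylic positions. Fallback with known chemistry, setting out from 7 and coming back at 9: cobalt-catalysed aerobic oxygenation with Co(salen), C16H14CoN2O2 (a divalent cobalt complex, 10 mol %), under O2 (1 atm) in DMF/CH2Cl2 1:1 at rt. Here a cobalt-bound superoxide abstracts the phenolic hydrogen and the cobalt–dioxygen unit couples at the para carbon, so the new oxygen comes from O2 and no N-oxyl or iodine reagent is needed. This is the established way to turn 2-methoxy-6-alkylphenols into 2-methoxy-6-alkyl-1,4-benzoquinones. No new compound arises on this way (F0).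

Step 3. Risks: the cross-metathesis is statistical and needs excess 5; a ruthenium hydride can move the allyl double bond into conjugation before metathesis, which would give a chain one carbon short that is hard to separate (1,4-benzoquinone, 10 mol %, suppresses this if it is seen); the waxy hydrocarbons from surplus 5 must be removed by chromatography. Fallback, setting out from 4 and coming back at 7: the phenol is silylated (TBSCl, imidazole, DMF, rt) to tert-butyl(2-allyl-6-methoxy-3-methylphenoxy)dimethylsilane F1. Anti-Markovnikov hydroboration with 9-BBN–H (THF, rt) gives 9-[3-(2-{[tert-butyl(dimethyl)silyl]oxy}-3-methoxy-6-methylphenyl)propyl]-9-borabicyclo[3.3.1]nonane F2. This is coupled in the same flask with cheap commercial 1-bromodocosane by an alkyl–alkyl Suzuki–Miyaura reaction (Pd(OAc)2 4 mol %, PCy3 8 mol %, K3PO4·H2O, THF, rt) to tert-butyl(6-methoxy-3-methyl-2-pentacosylphenoxy)dimethylsilane F3. Bu4NF (THF, rt) then frees 7. This builds the chain as 3 + 22 carbons through a C(sp3)–C(sp3) coupling and avoids both the alkene mixture and the hydrogenation.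

Step 2. Risks: the reacting ortho carbon is flanked by CH3; attack at the OCH3-bearing ortho carbon followed by a Cope shift gives some para-allyl isomer; 200 °C may cause some decomposition. Fallback, setting out from 1 and coming back at 7 (it bypasses 3, 4 and step 3): magnesium-mediated ortho-formylation (MgCl2, Et3N, paraformaldehyde, MeCN, reflux) places CHO on the only free ortho carbon and gives 2-hydroxy-3-methoxy-6-methylbenzaldehyde F4. Wittig olefination follows with excess ylide from tetracosyl(triphenyl)phosphonium bromide F5 (made from commercial 1-bromotetracosane and PPh3 in toluene at 110 °C; ylide formed with NaN(SiMe3)2, THF, −78 °C to rt). It gives 6-methoxy-3-methyl-2-[(1Z)-pentacos-1-en-1-yl]phenol F6. Hydrogenation (H2, 10% Pd/C, EtOAc/THF) gives 7. The chain position is then fixed by chelation-controlled formylation instead of a sigmatropic shift.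

**Further compounds**
F0 | step 4 | none | none
F1 | step 3 | tert-butyl(2-allyl-6-methoxy-3-methylphenoxy)dimethylsilane | C=CCc1c(C)ccc(OC)c1O[Si](C)(C)C(C)(C)C
F2 | step 3 | 9-[3-(2-{[tert-butyl(dimethyl)silyl]oxy}-3-methoxy-6-methylphenyl)propyl]-9-borabicyclo[3.3.1]nonane | COc1ccc(C)c(CCCB2C3CCCC2CCC3)c1O[Si](C)(C)C(C)(C)C
F3 | step 3 | tert-butyl(6-methoxy-3-methyl-2-pentacosylphenoxy)dimethylsilane | CCCCCCCCCCCCCCCCCCCCCCCCCc1c(C)ccc(OC)c1O[Si](C)(C)C(C)(C)C
F4 | step 2 | 2-hydroxy-3-methoxy-6-methylbenzaldehyde | COc1ccc(C)c(C=O)c1O
F5 | step 2 | tetracosyl(triphenyl)phosphonium bromide | CCCCCCCCCCCCCCCCCCCCCCCC[P+](c1ccccc1)(c1ccccc1)c1ccccc1.[Br-]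
F6 | step 2 | 6-methoxy-3-methyl-2-[(1Z)-pentacos-1-en-1-yl]phenol | CCCCCCCCCCCCCCCCCCCCCCC/C=C\c1c(C)ccc(OC)c1O
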